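At [E] = 0.0151 M, a living end L gains monomer exactly as fast as it gives it back; this ratio of the return constant to the addition constant is the balance point, known as the equilibrium monomer concentration, and [L] cancels out of it.

| setting | ochre | green |
|---|---|---|
| E | 0.050 M | 0.050 M |
| G | 5 mol% | 5 mol% |
| time | 15 s | 5.0 s |

    E + G → L + Q (k1 = 24.6 M⁻¹ s⁻¹)
    E + L → Q + L, rate k2*[L]*[E] (k2 = 15.2 M⁻¹ s⁻¹)
    Q + L → E + L, rate k3*[L] as long as [Q] is above zero (k3 = 0.230 s⁻¹)
    E → D (k4 = 0.0228 s⁻¹)
    L + Q → L.Q (k5 = 2.44 M⁻¹ s⁻¹)

1. which of the two ends with the longer chains by the average number of monomer units in a chain (chains begun, living or dead) ("neither" if they lie within 10%) (ochre / green / neither)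
2. average number of monomer units in a chain (chains begun, living or dead) at the end, ochre
3. average number of monomer units in a chain (chains begun, living or dead) at the end, green

- the average divides the monomer in chains by the number of chains begun, living and dead together
- run time (ochre): 15 s

Each chain begins with one unit, and each living end then gains the addition constant times [E], less the return constant, per second, which is 0.530 s⁻¹ at the charge. The lifetime of G at the charged [E] is 0.813 s, so green's time holds 6.15 lifetimes. I therefore take the chains begun as 0.00250 M in both flasks and dock each flask the growth of one lifetime, 0.431.

For the roof, I let E fall by its first-order loss to D, with no uptake into chains. For the floor, I start from the charge less 0.00250 M and let E fall at 0.0608 s⁻¹, adding the uptake by every end and allowing no return. Even this lower estimate of [E] stands at 0.0191 M at ochre's end, above the balance point, so in my reckoning each living end in ochre keeps a net gain from addition and return up to that time. Integrating [E] over each run gives: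

ochre: from 4.22 to 6.77

green: from 2.53 to 3.01

The floors are soft, since I leave out the pairing of L with Q, but ochre's floor lies above green's roof, so I commit to ochre.

The forecast says ochre, with 4.55 and 2.65, on the ground that “the longer ochre run ends with clearly longer chains”.

The simulation gives ochre, with 4.61 for ochre and 2.66 for green, each between my bounds.

The difference in time is the main reason for the gap: green carried to ochre's time reads 4.61, against 2.66. At ochre's end [E] is 0.0258 M, still above the balance point, so addition less return still comes to 0.162 s⁻¹ for each living end there, before the pairing of L with Q is counted. The balance point contains no [L]: the neighbour of green charged with 2 mol% of G also ends above it, at 0.0419 M, and although its Q is lower, 5.72% against 13.3% of the E charged, its average reads 2.87.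

The numbers of this flask are invented, and the outcome is calculated.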